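The runs were generated by integration with constants of no real substance, and the scatter is random.

14.2% of bis adduct after 15.0 h: that is Wednesday's run, with teal's temperature, reagent and time but half teal's substrate, and I bound teal from it.

| setting | Sunday's | Wednesday's | Monday's | amber | teal | grey | green | blue |
|---|---|---|---|---|---|---|---|---|
| substrate | 0.20 M | 0.10 M | 0.40 M | 0.20 M | 0.20 M | 0.20 M | 0.20 M (fed, over 12 h) | 0.20 M |
| reagent | 0.40 M | 0.40 M | 0.40 M | 0.400 M (fed, over 12 h) | 0.400 M | 0.400 M | 0.400 M | 0.400 M (in portions, 2, over 12 h) |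
| temperature | 95 °C | 110 °C | 95 °C | 110 °C | 110 °C |  |  | 110 °C |
| remark | run made earlier | run made earlier | run made earlier | all else is in the flask from the start; the feed brings no volume worth counting | everything together at the start | everything together at the start at 90 °C, warmed to 110 °C at 12 h | the addition at 90 °C, then warmed to 110 °C; the feed brings no volume worth counting | first portion at the start, last at 12 h |
| time |  |  |  | 15 h | 15 h | 15 h | 15 h | 15 h |

| run | time / h | bis adduct / % | first product / % | substrate / % |
|---|---|---|---|---|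
| Sunday's | 3.00 | 0.7 | 29.7 | 67.4 |
| Sunday's | 4.00 | 1.1 | 34.9 | 60.3 |
| Sunday's | 6.00 | 1.3 | 43.2 | 48.2 |
| Sunday's | 8.00 | 2.4 | 47.1 | 39.4 |
| Sunday's | 12.0 | 2.5 | 52.3 | 27.7 |
| Sunday's | 20.0 | 4.2 | 54.7 | 14.8 |
| Sunday's | 30.0 | 7.5 | 50.6 | 6.1 |
| Wednesday's | 2.00 | 1.2 | 48.8 | 42.4 |
| Wednesday's | 4.00 | 3.0 | 59.2 | 19.4 |
| Wednesday's | 6.00 | 5.7 | 58.2 | 7.9 |
| Wednesday's | 8.00 | 9.3 | 53.8 | 4.6 |
| Wednesday's | 10.0 | 9.5 | 48.8 | 1.5 |
| Wednesday's | 12.0 | 12.4 | 43.4 | 1.7 |
| Wednesday's | 15.0 | 14.2 | 36.4 | 0.5 |
| Monday's | 2.00 | 0.1 | 20.6 | 77.6 |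
| Monday's | 5.00 | 1.7 | 35.9 | 58.4 |
| Monday's | 8.00 | 1.0 | 41.3 | 46.4 |
| Monday's | 12.0 | 1.8 | 45.5 | 36.7 |
| Monday's | 20.0 | 2.7 | 47.1 | 26.4 |
| Monday's | 25.0 | 2.8 | 46.2 | 23.0 |
| Monday's | 30.0 | 3.3 | 45.8 | 19.9 |

(standard deviation of a reading: 0.5 percentage points)

* the flask that comes out highest in amount of bis adduct, in percent of the substrate charged, or "all alike" when all lie within 1.5 percentage points (amber / teal / grey / green / blue / all alike)
* bis adduct at the end, in percent of the substrate charged, amber
* bis adduct at the end, in percent of the substrate charged, teal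
* bis adduct at the end, in percent of the substrate charged, grey
* bis adduct at the end, in percent of the substrate charged, green
* bis adduct at the end, in percent of the substrate charged, blue



Let p be first product as a fraction of the substrate charged, r reagent as a fraction of its charge, b bis adduct. I assume

b per hour = g · r · p

I count one reagent per substrate converted and one per bis adduct, so Wednesday's r is 0.755 at 6.00 h and 0.716 at 15.0 h. Between those readings b climbs 8.5 percentage points, so

g = 0.0271 /h

This g is the share of first product turned into bis adduct per hour at full reagent; g · r is a pseudo-first-order constant, and 1/g is 36.9 h.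

Above: teal pays twice as much of its reagent per unit of conversion, so its r should stay lower; with p taken from Wednesday's run, that puts b under 14.2%.

Below: from 4.00 h on, I take teal's r at its floor, 0.431, and p at Wednesday's last reading, which gives 4.69%.

Tightened: if p follows Wednesday's, b scales with r. Of Wednesday's b, 78.9% forms after 4.00 h, so I use the ratio of r at both ends of that stretch:

upper: 14.2% × 0.582 / 0.791 = 10.4%

lower: 14.2% × 0.431 / 0.716 = 8.56%

The forecast puts teal at 9.7%, above my lower line and below my upper one, and it names teal as highest, with amber 5%, grey 4%, green 3.1%, blue 4.1%: “Teal is highest because it has both high reagent and hot time.”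

Teal gives 9.98%, the highest, and inside the bracket; amber gives 5.42%, grey 4.06%, green 3.13%, blue 4.08%.

    substrate + reagent → first product + by-product (k = 1.20 /M/h, Ea = 94.0 kJ/mol)
    reagent + first product → bis adduct + by-product (k = 0.0640 /M/h, Ea = 94.0 kJ/mol)
    first product → over-reaction product (k = 0.0630 /h, Ea = 113 kJ/mol)
    first product ⇌ isomer of the product (K = 0.150, k = 0.200 /h, Ea = 110 kJ/mol, ΔH = −51.0 kJ/mol)
    (constants at 110 °C)

At its end teal holds 45.8% of its reagent. Grey, hot from 12.0 h on, tests g: with the means of its r and p over the last hours, g gives 2.7 points, and grey's bis adduct rises 2.6 points.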